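**Retrosynthetic overview**
1. Bromophycolide H ⇐ phenol desilylation ⇐ 16-membered macrolactonisation at the C15 tertiary OH of a bis-bromohydrin seco acid (second ring formed).
2. The C10/C11 and C14/C15 bromohydrins ⇐ SN2 bromide opening of an (S,S),(S)-bis-epoxide ⇐ one ent-Shi epoxidation of the side-chain diene. C3=CH2 ⇐ C3 ketone.
3. Bromocyclohexanone (first ring formed, C2–C7 bond) ⇐ an enantiospecific bromonium ion released from a (6S,7R)-bromohydrin ester and trapped by a tethered (Z)-silyl enol ether.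
4. Key C–C bond, aryl–C1: aryl iodide plus vinyl ketone (two electrophilic carbons), joined through a 1-(silyloxy)allylnickel homoenolate equivalent. The same step delivers the regiodefined silyl enol ether.
5. Vinyl ketone ⇐ vinyl Grignard and Weinreb acetamide enolate plus (2R,3R)-epoxyfarnesyl triflate ⇐ Sharpless epoxidation of (E,E)-farnesol.

Assumption: locants C1–C15 run along the diterpene chain from the benzylic carbon (C1) to the ester-bearing carbon (C15). D-(−)-diethyl tartrate and the L-fructose-derived (ent-)Shi ketone are taken as purchasable chiral catalyst components.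

**Step 1**
Reactants: 1 methyl 4-hydroxy-3-iodobenzoate
Product: 2 methyl 3-iodo-4-(triisopropylsilyloxy)benzoate
Conditions: TIPSCl, imidazole, DMF, rt
Reagents that add atoms: triisopropylsilyl chloride CC(C)[Si](Cl)(C(C)C)C(C)C
Why: Standard silyl ether formation masks the phenol with a group that survives the Ni, Lewis-acid, basic-buffer and acylation steps and leaves under neutral fluoride conditions; no stereocentre is involved.

**Step 2**
Reactants: 3 (2E,6E)-farnesol
Product: 4 (2R,3R)-2,3-epoxyfarnesol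
Conditions: Ti(OiPr)4 (10 mol %), D-(−)-DET (12 mol %), TBHP, 4 Å MS, CH2Cl2, −20 °C
Reagents that add atoms: tert-butyl hydroperoxide CC(C)(C)OO
Why: The Sharpless asymmetric epoxidation is directed by the allylic OH, so only the C6=C7 alkene reacts, and the D-(−)-tartrate delivers oxygen to the face that gives the (2R,3R)-epoxide (future C6 and C7) in high ee.

**Step 3**
Reactants: 4 (2R,3R)-2,3-epoxyfarnesol; 5 N-methoxy-N-methylacetamide
Product: 8 3-[(2R,3R)-3-((3E)-4,8-dimethylnona-3,7-dienyl)-3-methyloxiran-2-yl]-N-methoxy-N-methylpropanamide, via amide lithium enolate 6 (not isolated), via epoxyfarnesyl triflate 7 (not isolated)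
Conditions: (a) 5, LDA, THF, −78 °C; (b) 4, Tf2O, 2,6-lutidine, CH2Cl2, −78 °C, cannulate into (a), −78 → −40 °C
Reagents that add atoms: none
Why: SN2 enolate alkylation of the primary triflate at −78 °C outruns attack on the trisubstituted epoxide, adds C3–C4 and leaves both stereocentres untouched.

**Step 4**
Reactants: 8 epoxy Weinreb amide
Product: 9 5-[(2R,3R)-3-((3E)-4,8-dimethylnona-3,7-dienyl)-3-methyloxiran-2-yl]pent-1-en-3-one
Conditions: CH2=CHMgBr, THF, −20 → 0 °C; cold aq NaH2PO4
Reagents that add atoms: vinylmagnesium bromide C=C[Mg]Br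
Why: In this Weinreb ketone synthesis the magnesium chelate stops over-addition, and the cold buffered quench avoids amine re-addition and epoxide opening; it installs C1=C2 as an enone.

**Step 5 (key step)**
Reactants: 9 epoxy vinyl ketone; 2 methyl 3-iodo-4-(triisopropylsilyloxy)benzoate
Product: 10 methyl 3-[(2Z,6R,7R,10E)-6,7-epoxy-7,11,15-trimethyl-3-(triethylsilyloxy)hexadeca-2,10,14-trienyl]-4-(triisopropylsilyloxy)benzoate
Conditions: NiCl2·dme (10 mol %), neocuproine (10 mol %), Mn, Et3SiCl, DMF, rt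
Reagents that add atoms: chlorotriethylsilane CC[Si](Cl)(CC)CC
Why: In this nickel-catalysed reductive conjugate arylation (cross-electrophile coupling), Ni(0), the enone and Et3SiCl form a 1-(silyloxy)allylnickel homoenolate equivalent that joins the normally electrophilic β-carbon C1 to the electrophilic aryl iodide carbon, and the silyl group fixes the enolate regiospecifically as the C2=C3 silyl enol ether, Z from the s-cis enone.

**Step 6**
Reactants: 10 epoxy silyl enol ether
Product: 11 methyl 3-[(2Z,6S,7R,10E)-6-bromo-7-hydroxy-7,11,15-trimethyl-3-(triethylsilyloxy)hexadeca-2,10,14-trienyl]-4-(triisopropylsilyloxy)benzoate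
Conditions: Li2NiBr4, THF, 0 °C → rt; pH 7 buffer
Reagents that add atoms: dilithium tetrabromonickelate [Li+].[Li+].[Ni+2].[Br-].[Br-].[Br-].[Br-]
Why: Soft, non-acidic bromide opens the trisubstituted epoxide by SN2 at the secondary carbon C6 with inversion (6R → 6S), leaves C7 as the (R)-tertiary alcohol and spares the enol ether.

**Step 7**
Reactants: 11 bromohydrin silyl enol ether
Product: 13 methyl 3-{[(1S,2S,3S)-3-bromo-2-((3E)-4,8-dimethylnona-3,7-dienyl)-2-methyl-6-oxocyclohexyl]methyl}-4-(triisopropylsilyloxy)benzoate, via tertiary trifluoroacetate 12 (not isolated)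
Conditions: (CF3CO)2O, 2,6-di-tert-butyl-4-methylpyridine, CH2Cl2, −78 → −40 °C; then TMSOTf (20 mol %), −78 °C
Reagents that add atoms: none
Why: Proposed new method: silyl triflate ionises the tertiary trifluoroacetate with anchimeric help from the anti C6 bromine to a configurationally defined bromonium ion, which the tethered (Z)-silyl enol ether opens at C7 anti to bromine through a chair transition state (net retention at C7; Br, side chain and CH2Ar all equatorial, which sets C7 and C2), the closest known reaction types being the Lewis-acid α-tert-alkylation of silyl enol ethers with SN1-active tertiary esters or halides (Reetz/Mukaiyama type) and the enantiospecific cyclisation of bromonium ions released from enantiopure bromohydrin esters.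

**Step 8**
Reactants: 13 bromocyclohexanone
Product: 14 methyl 3-{[(1R,2S,3S)-3-bromo-2-((3E)-4,8-dimethylnona-3,7-dienyl)-2-methyl-6-methylidenecyclohexyl]methyl}-4-(triisopropylsilyloxy)benzoate
Conditions: Zn, CH2Br2, TiCl4, THF/CH2Cl2, 0 °C → rt
Reagents that add atoms: dibromomethane BrCBr
Why: The Takai–Lombardo methylenation is non-basic, so the epimerisable C2 centre is kept, and it leaves esters, the silyl ether and the unactivated secondary bromide alone.

**Step 9**
Reactants: 14 methyl ester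
Product: 15 3-{[(1R,2S,3S)-3-bromo-2-((3E)-4,8-dimethylnona-3,7-dienyl)-2-methyl-6-methylidenecyclohexyl]methyl}-4-(triisopropylsilyloxy)benzoic acid
Conditions: Me3SnOH, 1,2-dichloroethane, 80 °C; 5 % HCl wash
Reagents that add atoms: trimethyltin hydroxide C[Sn](C)(C)O
Why: Tin hydroxide ester hydrolysis is essentially neutral and frees the acid without cleaving the base-labile aryl silyl ether or touching the bromide; it is placed before any epoxide or bromohydrin is present.

**Step 10**
Reactants: 15 diene acid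
Product: 16 3-{[(1R,2S,3S)-3-bromo-2-(2-{(2S,3S)-3-[2-((2S)-3,3-dimethyloxiran-2-yl)ethyl]-3-methyloxiran-2-yl}ethyl)-2-methyl-6-methylidenecyclohexyl]methyl}-4-(triisopropylsilyloxy)benzoic acid
Conditions: ent-Shi ketone (30 mol %), Oxone, K2CO3, Bu4NHSO4, MeCN–DMM/borate buffer, 0 °C; work-up at pH 5–6
Reagents that add atoms: potassium peroxymonosulfate (Oxone) [K+].[O-]S(=O)(=O)OO
Why: The Shi asymmetric epoxidation is reagent-controlled: the L-series ketone gives the (10S,11S)- and (14S)-epoxides in one operation, and the two trisubstituted alkenes react much faster than the hindered 1,1-disubstituted ring methylene.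

**Step 11**
Reactants: 16 bis-epoxy acid
Product: 17 3-{[(1R,2S,3S)-3-bromo-2-((3R,4S,7R)-3,7-dibromo-4,8-dihydroxy-4,8-dimethylnonyl)-2-methyl-6-methylidenecyclohexyl]methyl}-4-(triisopropylsilyloxy)benzoic acid
Conditions: Li2NiBr4 (excess), THF, 0 °C → rt; pH 5 buffer
Reagents that add atoms: dilithium tetrabromonickelate [Li+].[Li+].[Ni+2].[Br-].[Br-].[Br-].[Br-]
Why: SN2 epoxide opening by soft bromide at both secondary carbons inverts C10 and C14 (S → R) and retains (11S), giving the anti bromohydrins of the target.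

**Step 12**
Reactants: 17 seco acid
Product: 19 O-triisopropylsilyl bromophycolide H, via mixed anhydride 18 (not isolated)
Conditions: MNBA, DMAP, toluene (1 mM), syringe pump 16 h, 60 °C
Reagents that add atoms: none
Why: In this Shiina macrolactonisation the phenol is masked, the gem-dimethyl carbinol at C15 is the less hindered tertiary OH, and it closes an unstrained 16-membered ring whereas C11–OH would give a strained 12-membered metacyclophane; no stereocentre is touched.

**Step 13**
Reactants: 19 O-triisopropylsilyl bromophycolide H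
Product: 20 bromophycolide H
Conditions: HF·pyridine, THF/pyridine, 0 °C
Reagents that add atoms: none
Why: Fluoride desilylation of the aryl silyl ether under non-basic conditions avoids bromohydrin-to-epoxide closure and lactone cleavage.

**Compound list**
1 | methyl 4-hydroxy-3-iodobenzoate | COC(=O)c1ccc(O)c(I)c1 | starting material
2 | methyl 3-iodo-4-(triisopropylsilyloxy)benzoate | COC(=O)c1ccc(O[Si](C(C)C)(C(C)C)C(C)C)c(I)c1 | intermediate
3 | (2E,6E)-farnesol | CC(C)=CCC/C(C)=C/CC/C(C)=C/CO | starting material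
4 | (2R,3R)-2,3-epoxyfarnesol | CC(C)=CCC/C(C)=C/CC[C@@]1(C)O[C@@H]1CO | intermediate
5 | N-methoxy-N-methylacetamide | CC(=O)N(C)OC | starting material
6 | lithium enolate of N-methoxy-N-methylacetamide | [Li+].C=C([O-])N(C)OC | intermediate
7 | (2R,3R)-2,3-epoxyfarnesyl triflate | CC(C)=CCC/C(C)=C/CC[C@@]1(C)O[C@@H]1COS(=O)(=O)C(F)(F)F | intermediate
8 | epoxy Weinreb amide (6R,7R) | CC(C)=CCC/C(C)=C/CC[C@@]1(C)O[C@@H]1CCC(=O)N(C)OC | intermediate
9 | epoxy vinyl ketone (6R,7R) | CC(C)=CCC/C(C)=C/CC[C@@]1(C)O[C@@H]1CCC(=O)C=C | intermediate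
10 | (2Z,6R,7R,10E)-epoxy triethylsilyl enol ether aryl ester | CC(C)=CCC/C(C)=C/CC[C@@]1(C)O[C@@H]1CC/C(O[Si](CC)(CC)CC)=C/Cc2cc(C(=O)OC)ccc2O[Si](C(C)C)(C(C)C)C(C)C | intermediate
11 | (2Z,6S,7R,10E)-6-bromo-7-hydroxy silyl enol ether | CC(C)=CCC/C(C)=C/CC[C@@](C)(O)[C@@H](Br)CC/C(O[Si](CC)(CC)CC)=C/Cc1cc(C(=O)OC)ccc1O[Si](C(C)C)(C(C)C)C(C)C | intermediate
12 | (6S,7R)-6-bromo-7-trifluoroacetate of 11 | CC(C)=CCC/C(C)=C/CC[C@@](C)(OC(=O)C(F)(F)F)[C@@H](Br)CC/C(O[Si](CC)(CC)CC)=C/Cc1cc(C(=O)OC)ccc1O[Si](C(C)C)(C(C)C)C(C)C | intermediate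
13 | (1S,2S,3S)-bromocyclohexanone methyl ester | O=C1CC[C@H](Br)[C@@](C)(CC/C=C(C)/CCC=C(C)C)[C@@H]1Cc2cc(C(=O)OC)ccc2O[Si](C(C)C)(C(C)C)C(C)C | intermediate
14 | (1R,2S,3S)-methylidene cyclohexane methyl ester | C=C1CC[C@H](Br)[C@@](C)(CC/C=C(C)/CCC=C(C)C)[C@@H]1Cc2cc(C(=O)OC)ccc2O[Si](C(C)C)(C(C)C)C(C)C | intermediate
15 | diene acid | C=C1CC[C@H](Br)[C@@](C)(CC/C=C(C)/CCC=C(C)C)[C@@H]1Cc2cc(C(=O)O)ccc2O[Si](C(C)C)(C(C)C)C(C)C | intermediate
16 | (10S,11S,14S)-bis-epoxy acid | C=C1CC[C@H](Br)[C@@](C)(CC[C@@H]2O[C@@]2(C)CC[C@@H]3OC3(C)C)[C@@H]1Cc4cc(C(=O)O)ccc4O[Si](C(C)C)(C(C)C)C(C)C | intermediate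
17 | (2R,6S,7S,10R,11S,14R)-tribromo dihydroxy seco acid | C=C1CC[C@H](Br)[C@@](C)(CC[C@@H](Br)[C@@](C)(O)CC[C@@H](Br)C(C)(C)O)[C@@H]1Cc2cc(C(=O)O)ccc2O[Si](C(C)C)(C(C)C)C(C)C | intermediate
18 | mixed anhydride of 17 and 2-methyl-6-nitrobenzoic acid | C=C1CC[C@H](Br)[C@@](C)(CC[C@@H](Br)[C@@](C)(O)CC[C@@H](Br)C(C)(C)O)[C@@H]1Cc2cc(C(=O)OC(=O)c3c(C)cccc3[N+](=O)[O-])ccc2O[Si](C(C)C)(C(C)C)C(C)C | intermediate
19 | O-triisopropylsilyl bromophycolide H | C=C1CC[C@H](Br)[C@@]2(C)CC[C@@H](Br)[C@@](C)(O)CC[C@@H](Br)C(C)(C)OC(=O)c3ccc(O[Si](C(C)C)(C(C)C)C(C)C)c(c3)C[C@H]12 | intermediate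
20 | bromophycolide H | C=C1CC[C@H](Br)[C@@]2(C)CC[C@@H](Br)[C@@](C)(O)CC[C@@H](Br)C(C)(C)OC(=O)c3ccc(O)c(c3)C[C@H]12 | target

**Totals**
- Total step count: 13.
- Longest linear sequence: 12 (steps 2–13, from farnesol).

**Three steps most likely to fail**

Step 5. Et3SiCl and Mn(II) salts in DMF may open the γ,δ-epoxy ketone, and the bulky ortho-silyloxy iodide may couple slowly. The fallback sets out from 9 and 2. A Heck arylation (Pd(OAc)2, Bu4NCl, NaHCO3, DMF) gives the (E)-aryl enone F1. Rhodium-catalysed 1,4-hydrosilylation with Et3SiH (RhCl(PPh3)3, benzene) then delivers the same regiodefined (Z)-silyl enol ether and comes back to the route at 10.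

Step 7. Trifluoroacetylation may touch the enol ether, or the ion may eliminate or pass Br+ to the side-chain alkenes before C–C bond formation. The fallback sets out from 11. Catalytic CSA with 4 Å sieves expels triethylsilanol and closes the C7 hydroxyl onto C3 to give the cyclic bromo enol ether F2, a 2-alkylidene tetrahydropyran. Me2AlCl at −78 °C then ionises the tertiary C7–O bond, and the aluminium enolate recombines through C2 (Ferrier/Petasis-type O-to-C rearrangement). This comes back to the route at 13.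

Step 12. Acylation of a tertiary, β-brominated alcohol is slow, so oligomers, C11 acylation or epoxide formation may win. The fallback sets out from 16. Neutral treatment with 1-bromo-N,N,2-trimethylpropenylamine gives the bis-epoxy acyl bromide F3. Catalytic Bu4NBr at high dilution (toluene, 60 °C) opens the terminal epoxide at C14 with inversion, and the tertiary alkoxide is acylated in the same event (halide-catalysed addition of an acyl halide to an epoxide). This gives the 10,11-epoxy macrolactone F4. Li2NiBr4 then opens the remaining epoxide and the route is rejoined at 19.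

**Further compounds**
F1 | step 5 | methyl 3-[(1E)-5-((2R,3R)-3-((3E)-4,8-dimethylnona-3,7-dienyl)-3-methyloxiran-2-yl)-3-oxopent-1-enyl]-4-(triisopropylsilyloxy)benzoate | CC(C)=CCC/C(C)=C/CC[C@@]1(C)O[C@@H]1CCC(=O)/C=C/c2cc(C(=O)OC)ccc2O[Si](C(C)C)(C(C)C)C(C)C
F2 | step 7 | methyl 3-{(2Z)-2-[(5S,6R)-5-bromo-6-((3E)-4,8-dimethylnona-3,7-dienyl)-6-methyloxan-2-ylidene]ethyl}-4-(triisopropylsilyloxy)benzoate | CC(C)=CCC/C(C)=C/CC[C@@]1(C)O/C(=C\Cc2cc(C(=O)OC)ccc2O[Si](C(C)C)(C(C)C)C(C)C)CC[C@@H]1Br
F3 | step 12 | acyl bromide of bis-epoxy acid 16 | C=C1CC[C@H](Br)[C@@](C)(CC[C@@H]2O[C@@]2(C)CC[C@@H]3OC3(C)C)[C@@H]1Cc4cc(C(=O)Br)ccc4O[Si](C(C)C)(C(C)C)C(C)C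
F4 | step 12 | O-triisopropylsilyl (10S,11S)-10,11-epoxy-14-bromo macrolactone | C=C1CC[C@H](Br)[C@@]2(C)CC[C@@H]4O[C@@]4(C)CC[C@@H](Br)C(C)(C)OC(=O)c3ccc(O[Si](C(C)C)(C(C)C)C(C)C)c(c3)C[C@H]12
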